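The readings are calculated on assumed constants, and the scatter is random.

- A small charge, 0.75 M in the north-west run, made target at 8.10 mM min⁻¹ over the first 10.0 min.
- The north-east run, with 3 M, made 18.5 mM min⁻¹ over 12.0 min. The rate rose less than the charge.

all flasks: gas phase 190 mM (held)
- north-west: starting material 0.75 M; run made earlier
- north-east: starting material 3 M; run made earlier
- flask: starting material 1.5 M; time 30 min

- north-west (time / min: target / %, starting material / %): 10.0: 10.8, 89.9; 20.0: 19.6, 79.2; 25.0: 22.0, 75.9; 40.0: 27.0, 68.5
- north-east (time / min: target / %, starting material / %): 5.00: 2.7, 97.1; 12.0: 7.4, 92.8; 25.0: 13.3, 86.2; 40.0: 19.1, 79.9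

(readings scatter by 0.3 percentage points)

1. how much target there is at 30 min, in percent of the starting material charged
2. the change that raises the amount of target at 30 min, in percent of the starting material charged most ("none" if none brings more than 2 percentage points) (midnight / autumn / none)
3. amount of target at 30 min, in percent of the starting material charged, after midnight

- midnight: doubling the saturation concentration of gas phase, all else as stated
- autumn: doubling the transfer coefficient of the gas phase, all else as stated

- the analysis behind the earlier runs scatters by 0.3 percentage points, standard deviation
- at the start none of the gas phase is in solution

- I read this as two resistances in series, with supply the most the gas crossing delivers: rate = supply / (1 + crossing charge / charge).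
- Read off the two rates, with their scatter, my value was 2.24 M for the crossing charge: the charge at which, in this law, the gas crossing takes over from the reaction as the rate-limiting step.
- I turned the question round. In this law midnight multiplies the rate by 2, and for autumn to match that, the charge must stand far above the crossing charge.
- This flask held 1.5 M, below my reading of the crossing charge. So I expected autumn to multiply the rate by 1.25, and I chose midnight.
- The forecast said 19.6%, midnight and 29%: “Doubling saturation roughly doubles the rate but probably speeds deactivation”.
- This flask gave 20.7%, and 33.7% after midnight. Midnight gained 13 percentage points, more than autumn.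

    gas phase ⇌ dissolved gas, rate k1*(csat - [dissolved gas]) (kL = 0.00272 s⁻¹)
    starting material + dissolved gas ⇌ target (K = 3.30 L mol⁻¹, k = 0.00343 L mol⁻¹ s⁻¹)
    dissolved gas + target → over-reacted product (k = 8.72 × 10⁻⁴ L mol⁻¹ s⁻¹)
    dissolved gas ⇌ dormant form (K = 3.39, k = 3.52 × 10⁻⁴ s⁻¹)

- Autumn gained 5.4 points in this flask, and my factor gave 5.2 points. For the neighbour flask with 0.60 M, the crossing charge gave 27.3%, and it held 25.3%. The crossing resistance and the backward run each held down part of the target in this flask: removing the resistance gave 32.2%, and removing the backward run gave 30.7%. The path to dormant form was not the reason: removing it took this flask from 20.7% to 21.7%.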